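**Retrosynthetic overview**

1. Target 25 ← hydroxyquinone 24 ← methoxyquinone 23 ← trimethoxy arene 22: ring C is carried as an 11,12,14-trimethoxy arene and oxidised, demethylated and acetylated last; 22 ← 19 by removal of a temporary C3 ketone.
2. Ring B is closed last: C7–C8 by 6-endo arene–epoxide cyclization of 17, then dehydration of the C6 alcohol to the C6=C7 alkene, which erases the auxiliary stereocenter C6.
3. Key disconnection (C5–C10 and C4–C19 in one flask): 17 ← acyclic enol carbonate 14 by an iron-hydride radical–polar crossover; the C10 radical adds to C5 of the C3-keto enone (ring A), then the C4 enolate attacks the carbonate carbon C19 held on O–C20 (lactone ring).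
4. Enabling feature: C19 (on C4) and C20 (on C10) are both β and 1,3-diaxial on ring A and are joined through the lactone oxygen, and the CH carbon C5 lies between C4 and C10; a C4=C5 alkene can therefore be spanned by C10 and by the O-tethered C19 in one event, and one bought stereocenter (C6, from (R)-glycidol) relays to C5, C10 and C4.
5. 14 ← aryl acetaldehyde 7 + dienone 12 (Michael addition, then O-acylation of the aldehyde enol); ring order: C (bought) → A + lactone (key step) → B.

Key step: step 9

Remark: abietane numbering is used for all intermediates (ring A = C1–C5, C10; ring B = C5–C10; ring C = C8, C9, C11–C14; C18 = methyl on C4; C19 = carbonyl carbon on C4; C20 = CH2 on C10).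
Remark (assumption): phosphonate 9 is taken as a purchasable Horner–Wadsworth–Emmons reagent.
Remark (assumption): the C10 radical is taken to add to C5 anti to the allylic C6–O bond; this choice fixes (R)-glycidol as the chiral starting material.

**Step 1**
Reactants: 1 1,2,4-trimethoxybenzene
Product: 3 2-(2,3,6-trimethoxyphenyl)propan-2-ol, via (2,3,6-trimethoxyphenyl)lithium 2 (not isolated)
Conditions: n-BuLi, TMEDA, THF, 0 °C; then acetone, −78 → 23 °C
Reagents that add atoms: acetone, CC(C)=O
Why: Directed ortho-lithiation takes place at the C–H flanked by two methoxy groups, and the aryllithium adds to acetone (1,2-addition).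

**Step 2**
Reactants: 3 2-(2,3,6-trimethoxyphenyl)propan-2-ol
Product: 4 1,2,4-trimethoxy-3-(propan-2-yl)benzene
Conditions: Et3SiH, CF3CO2H, CH2Cl2, 0 → 23 °C
Reagents that add atoms: none
Why: Ionic hydrogenation; the tertiary benzylic alcohol ionises in acid and the cation is reduced by the silane.

**Step 3**
Reactants: 4 1,2,4-trimethoxy-3-(propan-2-yl)benzene
Product: 6 2-[2,3,5-trimethoxy-4-(propan-2-yl)phenyl]ethan-1-ol, via [2,3,5-trimethoxy-4-(propan-2-yl)phenyl]lithium 5 (not isolated)
Conditions: n-BuLi, TMEDA, Et2O, 0 → 23 °C; then ethylene oxide, −78 → 0 °C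
Reagents that add atoms: ethylene oxide, C1CO1
Why: Second directed ortho-lithiation should occur at the more acidic C–H next to the 1,2-dimethoxy pair (one ortho and two meta oxygens; the other C–H is para to a methoxy group and its ortho-methoxy is twisted by the isopropyl group), followed by epoxide opening by the aryllithium.

**Step 4**
Reactants: 6 2-[2,3,5-trimethoxy-4-(propan-2-yl)phenyl]ethan-1-ol
Product: 7 2-[2,3,5-trimethoxy-4-(propan-2-yl)phenyl]acetaldehyde
Conditions: Dess–Martin periodinane, CH2Cl2, 0 → 23 °C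
Reagents that add atoms: none
Why: Dess–Martin oxidation of a primary alcohol stops at the aldehyde under neutral conditions that the electron-rich arene tolerates.

**Step 5**
Reactants: 8 (R)-glycidol [(2R)-oxiran-2-ylmethanol]; 9 diethyl [1-(methoxy(methyl)amino)-1-oxopropan-2-yl]phosphonate
Product: 11 (2E)-N-methoxy-N,2-dimethyl-3-[(2R)-oxiran-2-yl]prop-2-enamide, via (2S)-oxirane-2-carbaldehyde 10 (not isolated)
Conditions: Dess–Martin periodinane, CH2Cl2, 0 °C; then 9, LiCl, DBU, MeCN, 0 °C
Reagents that add atoms: none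
Why: Dess–Martin oxidation followed by Horner–Wadsworth–Emmons olefination with the α-methyl phosphonate should give the E trisubstituted alkene; the epoxide stereocenter is not enolisable and is carried through unchanged (its descriptor changes only formally in 10).

**Step 6**
Reactants: 11 (2E)-N-methoxy-N,2-dimethyl-3-[(2R)-oxiran-2-yl]prop-2-enamide
Product: 12 (4E)-4-methyl-5-[(2R)-oxiran-2-yl]penta-1,4-dien-3-one
Conditions: CH2=CHMgBr, THF, −78 → −20 °C
Reagents that add atoms: vinylmagnesium bromide, C=C[Mg]Br
Why: Weinreb ketone synthesis; the chelated tetrahedral adduct prevents over-addition, and the epoxide should not react with the Grignard reagent at low temperature without copper.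

**Step 7**
Reactants: 7 2-[2,3,5-trimethoxy-4-(propan-2-yl)phenyl]acetaldehyde; 12 (4E)-4-methyl-5-[(2R)-oxiran-2-yl]penta-1,4-dien-3-one
Product: 13 (6E)-6-methyl-5-oxo-7-[(2R)-oxiran-2-yl]-2-[2,3,5-trimethoxy-4-(propan-2-yl)phenyl]hept-6-enal (both C2 epimers)
Conditions: pyrrolidine (20 mol %), AcOH (20 mol %), CH2Cl2, 0 °C
Reagents that add atoms: none
Why: Enamine-catalysed Michael addition of the α-aryl aldehyde to the unsubstituted vinyl terminus of the cross-conjugated dienone; the new centre (C10) forms as both epimers, which does not matter because it becomes sp2 in step 8.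

**Step 8**
Reactants: 13 (6E)-6-methyl-5-oxo-7-[(2R)-oxiran-2-yl]-2-[2,3,5-trimethoxy-4-(propan-2-yl)phenyl]hept-6-enal
Product: 14 (6E)-6-methyl-5-oxo-7-[(2R)-oxiran-2-yl]-2-[2,3,5-trimethoxy-4-(propan-2-yl)phenyl]hepta-1,6-dien-1-yl phenyl carbonate (1E/1Z mixture)
Conditions: PhOC(O)Cl, Et3N, DMAP (cat.), CH2Cl2, 0 °C
Reagents that add atoms: phenyl chloroformate, O=C(Cl)Oc1ccccc1
Why: Enol ester formation by O-acylation of the enol of the most acidic carbonyl group (the α-aryl aldehyde); both alkene isomers converge in step 9.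

**Step 9**
Reactants: 14 (6E)-6-methyl-5-oxo-7-[(2R)-oxiran-2-yl]-2-[2,3,5-trimethoxy-4-(propan-2-yl)phenyl]hepta-1,6-dien-1-yl phenyl carbonate
Product: 17 (6R)-6,7-epoxy-11,12,14-trimethoxy-3-oxo-7,8-seco-abieta-8,11,13-trien-19,20-olide (5α-H; lactone bridge β; 4-methyl α), via tertiary benzylic radical 15 (not isolated), via ring A enolate 16 (not isolated)
Conditions: Fe(acac)3 [iron tris(acetylacetonate)] (30 mol %), PhSiH2(Oi-Pr) (slow addition), THF, 0 → 23 °C, no protic co-solvent
Reagents that add atoms: none
Why: Proposed new method: an iron hydride formed from Fe(acac)3 and the silane transfers a hydrogen atom to C20 of the electron-rich enol carbonate (not to the electron-poor enone), the tertiary benzylic C10 radical adds to C5 of the enone (6-endo-trig, ring A), the C4 α-keto radical is reduced by divalent iron to the trivalent iron enolate, and this regiospecific enolate attacks the phenyl carbonate carbon C19 held on O–C20 (6-exo-trig acyl substitution, lactone ring), phenoxide leaving and re-forming the hydride with the silane. The closest known reaction type is the iron-hydride-initiated radical–polar crossover annulation (Giese cyclization followed by intramolecular aldol); here the enolate is intercepted by a Claisen-type C-acylation, and the protic co-solvent is left out so that acyl transfer can outrun protonation. C5 is controlled by the bought C6 stereocenter: allylic 1,3-strain with the C4 methyl holds H6 in the enone plane and the radical should add anti to the C6–O bond, which for (6R) gives 5α-H. C10 is set relative to C5 in a chair-like transition state with the bulky aryl group pseudo-equatorial (anti to C4) and the CH2O arm pseudo-axial; C4 is set by the tether, because C19 can reach the enolate only on the face that carries C20, which leaves the methyl α. The step needs 6-endo over 5-exo closure (polarity match at the β-carbon, fully substituted α-carbon), C- over O-acylation (only C4 gives a six-membered ring) and acylation at C4 and not C2 (the enolate is generated at C4 only).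

**Step 10**
Reactants: 17 (6R)-6,7-epoxy-11,12,14-trimethoxy-3-oxo-7,8-seco-abieta-8,11,13-trien-19,20-olide
Product: 18 6α-hydroxy-11,12,14-trimethoxy-3-oxo-abieta-8,11,13-trien-19,20-olide
Conditions: BF3·OEt2, CH2Cl2, −78 → −30 °C
Reagents that add atoms: none
Why: Lewis-acid-promoted arene–epoxide cyclization (intramolecular Friedel–Crafts alkylation); C8, ortho and para to methoxy groups, should open the epoxide at its terminal carbon C7 in the 6-endo mode, and C6 keeps its configuration as the 6α-alcohol.

**Step 11**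
Reactants: 18 6α-hydroxy-11,12,14-trimethoxy-3-oxo-abieta-8,11,13-trien-19,20-olide
Product: 19 11,12,14-trimethoxy-3-oxo-abieta-6,8,11,13-tetraen-19,20-olide
Conditions: Burgess reagent, PhMe, 60 °C
Reagents that add atoms: none
Why: Burgess dehydration (syn elimination) should remove the benzylic hydrogen at C7 and give the arene-conjugated C6=C7 alkene, which deletes the auxiliary stereocenter C6; C5 is not affected.

**Step 12**
Reactants: 19 11,12,14-trimethoxy-3-oxo-abieta-6,8,11,13-tetraen-19,20-olide
Product: 20 3β-hydroxy-11,12,14-trimethoxy-abieta-6,8,11,13-tetraen-19,20-olide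
Conditions: NaBH4, MeOH/CH2Cl2, −20 °C
Reagents that add atoms: none
Why: Borohydride reduction of the ketone, with hydride expected from the α face to give the equatorial 3β-alcohol (its configuration is irrelevant, since C3 is deoxygenated in step 14); the hindered lactone should not be reduced.

**Step 13**
Reactants: 20 3β-hydroxy-11,12,14-trimethoxy-abieta-6,8,11,13-tetraen-19,20-olide
Product: 21 O-(11,12,14-trimethoxy-19,20-olido-abieta-6,8,11,13-tetraen-3β-yl) 1H-imidazole-1-carbothioate
Conditions: 1,1'-thiocarbonyldiimidazole, DMAP (cat.), ClCH2CH2Cl, 70 °C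
Reagents that add atoms: 1,1'-thiocarbonyldiimidazole, S=C(n1ccnc1)n1ccnc1
Why: Thioacylation of the secondary alcohol gives the thiocarbonyl derivative needed for radical deoxygenation.

**Step 14**
Reactants: 21 O-(11,12,14-trimethoxy-19,20-olido-abieta-6,8,11,13-tetraen-3β-yl) 1H-imidazole-1-carbothioate
Product: 22 11,12,14-trimethoxy-abieta-6,8,11,13-tetraen-19,20-olide
Conditions: Bu3SnH, AIBN (cat.), PhMe, 100 °C
Reagents that add atoms: none
Why: Barton–McCombie deoxygenation; the stannyl radical adds to the thiocarbonyl group, the C3–O bond fragments and the secondary C3 radical is reduced by the stannane.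

**Step 15**
Reactants: 22 11,12,14-trimethoxy-abieta-6,8,11,13-tetraen-19,20-olide
Product: 23 12-methoxy-11,14-dioxo-abieta-6,8,12-trien-19,20-olide
Conditions: (NH4)2Ce(NO3)6, MeCN/H2O, 0 °C
Reagents that add atoms: water, O
Why: Oxidative demethylation of the para-dimethoxy pair (C11, C14) by tetravalent cerium should give the para-quinone and leave the C12 methoxy group as a vinylogous ester.

**Step 16**
Reactants: 23 12-methoxy-11,14-dioxo-abieta-6,8,12-trien-19,20-olide
Product: 24 12-hydroxy-11,14-dioxo-abieta-6,8,12-trien-19,20-olide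
Conditions: BCl3, CH2Cl2, −78 → 0 °C; then H2O
Reagents that add atoms: none
Why: Chelation-assisted demethylation; boron trichloride cleaves the methyl vinylogous ester next to the C11 carbonyl and should leave the lactone intact.

**Step 17**
Reactants: 24 12-hydroxy-11,14-dioxo-abieta-6,8,12-trien-19,20-olide
Product: 25 (4S,5R,10R)-12-acetoxy-11,14-dioxo-abieta-6,8,12-trien-19,20-olide (target)
Conditions: Ac2O, pyridine, DMAP (cat.), CH2Cl2, 0 → 23 °C
Reagents that add atoms: acetic anhydride, CC(=O)OC(C)=O
Why: O-acetylation (esterification) of the acidic 12-hydroxyquinone gives the target; no stereocenter is touched.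

**Compound list**

1 | 1,2,4-trimethoxybenzene | COc1ccc(OC)c(OC)c1 | starting material
2 | (2,3,6-trimethoxyphenyl)lithium, formed in the flask | [Li]c1c(OC)ccc(OC)c1OC | intermediate
3 | 2-(2,3,6-trimethoxyphenyl)propan-2-ol | CC(C)(O)c1c(OC)ccc(OC)c1OC | intermediate
4 | 1,2,4-trimethoxy-3-(propan-2-yl)benzene | CC(C)c1c(OC)ccc(OC)c1OC | intermediate
5 | [2,3,5-trimethoxy-4-(propan-2-yl)phenyl]lithium, formed in the flask | CC(C)c1c(OC)cc([Li])c(OC)c1OC | intermediate
6 | 2-[2,3,5-trimethoxy-4-(propan-2-yl)phenyl]ethan-1-ol | CC(C)c1c(OC)cc(CCO)c(OC)c1OC | intermediate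
7 | 2-[2,3,5-trimethoxy-4-(propan-2-yl)phenyl]acetaldehyde | CC(C)c1c(OC)cc(CC=O)c(OC)c1OC | intermediate
8 | (R)-glycidol, (2R)-oxiran-2-ylmethanol | OC[C@@H]1CO1 | starting material
9 | diethyl [1-(methoxy(methyl)amino)-1-oxopropan-2-yl]phosphonate | CCOP(=O)(OCC)C(C)C(=O)N(C)OC | starting material
10 | (2S)-oxirane-2-carbaldehyde, formed in the flask | O=C[C@@H]1CO1 | intermediate
11 | (2E)-N-methoxy-N,2-dimethyl-3-[(2R)-oxiran-2-yl]prop-2-enamide | CON(C)C(=O)/C(C)=C/[C@@H]1CO1 | intermediate
12 | (4E)-4-methyl-5-[(2R)-oxiran-2-yl]penta-1,4-dien-3-one | C=CC(=O)/C(C)=C/[C@@H]1CO1 | intermediate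
13 | (6E)-6-methyl-5-oxo-7-[(2R)-oxiran-2-yl]-2-[2,3,5-trimethoxy-4-(propan-2-yl)phenyl]hept-6-enal, both C2 epimers | O=CC(CCC(=O)/C(C)=C/[C@@H]1CO1)c1cc(OC)c(C(C)C)c(OC)c1OC | intermediate
14 | (6E)-6-methyl-5-oxo-7-[(2R)-oxiran-2-yl]-2-[2,3,5-trimethoxy-4-(propan-2-yl)phenyl]hepta-1,6-dien-1-yl phenyl carbonate, 1E/1Z mixture (enol alkene drawn without geometry) | O=C(Oc1ccccc1)OC=C(CCC(=O)/C(C)=C/[C@@H]1CO1)c1cc(OC)c(C(C)C)c(OC)c1OC | intermediate
15 | tertiary benzylic C10 radical formed from 14 by hydrogen-atom transfer to C20, formed in the flask | COc1cc(c(OC)c(OC)c1C(C)C)[C](COC(=O)Oc1ccccc1)CCC(=O)/C(C)=C/[C@@H]1CO1 | intermediate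
16 | ring A C3–C4 enolate after C5–C10 closure (iron-bound, drawn as the free enolate anion), formed in the flask | COc1cc(c(OC)c(OC)c1C(C)C)[C@@]1(COC(=O)Oc2ccccc2)CCC([O-])=C(C)[C@@H]1[C@@H]1CO1 | intermediate
17 | (6R)-6,7-epoxy-11,12,14-trimethoxy-3-oxo-7,8-seco-abieta-8,11,13-trien-19,20-olide (5α-H, 4α-methyl, lactone on the β face) | COc1cc(c(OC)c(OC)c1C(C)C)[C@]12CCC(=O)[C@](C)(C(=O)OC1)[C@@H]2[C@@H]1CO1 | intermediate
18 | 6α-hydroxy-11,12,14-trimethoxy-3-oxo-abieta-8,11,13-trien-19,20-olide | COc1c(C(C)C)c(OC)c2c(c1OC)[C@]13CCC(=O)[C@](C)(C(=O)OC1)[C@@H]3[C@@H](O)C2 | intermediate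
19 | 11,12,14-trimethoxy-3-oxo-abieta-6,8,11,13-tetraen-19,20-olide | COc1c(C(C)C)c(OC)c2c(c1OC)[C@]13CCC(=O)[C@](C)(C(=O)OC1)[C@@H]3C=C2 | intermediate
20 | 3β-hydroxy-11,12,14-trimethoxy-abieta-6,8,11,13-tetraen-19,20-olide | COc1c(C(C)C)c(OC)c2c(c1OC)[C@]13CC[C@H](O)[C@](C)(C(=O)OC1)[C@@H]3C=C2 | intermediate
21 | O-(11,12,14-trimethoxy-19,20-olido-abieta-6,8,11,13-tetraen-3β-yl) 1H-imidazole-1-carbothioate | COc1c(C(C)C)c(OC)c2c(c1OC)[C@]13CC[C@H](OC(=S)n4ccnc4)[C@](C)(C(=O)OC1)[C@@H]3C=C2 | intermediate
22 | 11,12,14-trimethoxy-abieta-6,8,11,13-tetraen-19,20-olide | COc1c(C(C)C)c(OC)c2c(c1OC)[C@]13CCC[C@](C)(C(=O)OC1)[C@@H]3C=C2 | intermediate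
23 | 12-methoxy-11,14-dioxo-abieta-6,8,12-trien-19,20-olide | COC1=C(C(C)C)C(=O)C2=C(C1=O)[C@]13CCC[C@](C)(C(=O)OC1)[C@@H]3C=C2 | intermediate
24 | 12-hydroxy-11,14-dioxo-abieta-6,8,12-trien-19,20-olide | OC1=C(C(C)C)C(=O)C2=C(C1=O)[C@]13CCC[C@](C)(C(=O)OC1)[C@@H]3C=C2 | intermediate
25 | (4S,5R,10R)-12-acetoxy-11,14-dioxo-abieta-6,8,12-trien-19,20-olide | CC(=O)OC1=C(C(C)C)C(=O)C2=C(C1=O)[C@]13CCC[C@](C)(C(=O)OC1)[C@@H]3C=C2 | target

**Step count and risks**

Total step count: 17. Longest linear sequence: 15 steps (steps 1–4, then 7–17).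

Steps most likely to fail:

1. Step 9 (carries the label). What may go wrong: the stabilised benzylic radical is reduced, or the C4 enolate is protonated, before acyl transfer, so that ring A closes without the lactone; face selectivity at C5 or C10 may also erode. Fallback with known chemistry, from 14 back to 17: the hydrogen-atom-transfer Giese cyclization is run under the usual protic conditions (Fe(acac)3, PhSiH3, EtOH/ethylene glycol), which should stop at the ring A ketone with intact phenyl carbonate F1 (C4 epimers). Silylation under equilibrating conditions (Me3SiCl, Et3N, DMF, 60 °C) should give the more substituted C3–C4 silyl enol ether F2. Anhydrous fluoride (TASF, THF, −40 °C) then releases the C4 enolate, which closes the lactone by intramolecular C-acylation and gives 17.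

2. Step 10. What may go wrong: the activated epoxide is opened at C6 by the lactone or ketone carbonyl oxygen (five-membered participation), or by 5-exo arylation, in place of 6-endo arylation at C7. Fallback, from 17 back to 19: the epoxide is opened reductively at C6 with Cp2TiCl (made from Cp2TiCl2 and Zn; trivalent titanium) and 1,4-cyclohexadiene to the primary C7 alcohol F3. Dess–Martin oxidation gives the C7 aldehyde F4. Acid-catalysed Friedel–Crafts hydroxyalkylation with dehydration (TsOH, PhMe, 60 °C) then closes ring B and gives 19 directly, bypassing 18.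

3. Step 15. What may go wrong: the cerium oxidant attacks the electron-rich C6=C7 styrene, or demethylation takes the ortho course (C11/C12) to an ortho-quinone. Fallback, from 22 back to 24: all three methyl ethers are cleaved (BBr3, CH2Cl2, −78 → 0 °C) to the 11,12,14-trihydroxy arene F5, and this hydroquinone is oxidised mildly (Ag2O, or air) to hydroxyquinone 24, bypassing 23 and step 16.

**Further compounds**

F1 | step 9 | (6R)-6,7-epoxy-11,12,14-trimethoxy-3-oxo-7,8-seco-19-nor-abieta-8,11,13-trien-20-yl phenyl carbonate (C4 epimers) | COc1cc(c(OC)c(OC)c1C(C)C)[C@@]1(COC(=O)Oc2ccccc2)CCC(=O)C(C)[C@@H]1[C@@H]1CO1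
F2 | step 9 | (6R)-6,7-epoxy-11,12,14-trimethoxy-3-(trimethylsilyloxy)-7,8-seco-19-nor-abieta-3,8,11,13-tetraen-20-yl phenyl carbonate | COc1cc(c(OC)c(OC)c1C(C)C)[C@@]1(COC(=O)Oc2ccccc2)CCC(O[Si](C)(C)C)=C(C)[C@@H]1[C@@H]1CO1
F3 | step 10 | 7-hydroxy-11,12,14-trimethoxy-3-oxo-7,8-seco-abieta-8,11,13-trien-19,20-olide | COc1cc(c(OC)c(OC)c1C(C)C)[C@]12CCC(=O)[C@](C)(C(=O)OC1)[C@@H]2CCO
F4 | step 10 | 11,12,14-trimethoxy-3,7-dioxo-7,8-seco-abieta-8,11,13-trien-19,20-olide | COc1cc(c(OC)c(OC)c1C(C)C)[C@]12CCC(=O)[C@](C)(C(=O)OC1)[C@@H]2CC=O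
F5 | step 15 | 11,12,14-trihydroxy-abieta-6,8,11,13-tetraen-19,20-olide | Oc1c(C(C)C)c(O)c2c(c1O)[C@]13CCC[C@](C)(C(=O)OC1)[C@@H]3C=C2
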